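Ring labels: A is the benzoate ring carrying CHO, B the arene annulated to dihydropyranone D, C the central seven-membered lactone-ether. Ring B is made last. Chromanone atoms C4a, C5, C8 and C8a already sit in 5-acetyl-2,2,6-trimethyl-2,3-dihydropyran-4-one. The adjacent oxygen-bearing pair C6 (ether O) and C7 (lactone O) has exactly the oxidation pattern of an aryloxyacetate. The congested ether oxygen is therefore fixed to an sp3 CH2 on ring A by simple alkylation. In one operation the 6-methyl dienolate of the pyranone is acylated by this ester, the ArOCH2 carbon closes onto the acetyl carbonyl, and loss of water aromatises ring B: two C–C bonds, one ring.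

Key step: step 8

Remark: orsellinic acid is taken as the commercial entry to ring A. A tert-butyl group can be placed on the free acid at oxygen, whereas exchange of a di-ortho-substituted methyl ester would need attack at the shielded carbonyl carbon. Polycarbonyl compounds are drawn as keto tautomers. The target has no stereocentre.

Step 1
Reactants: 1 pentane-2,4-dione; 2 3-methylbut-2-enoyl chloride
Product: 3 3-acetyl-6-methylhept-5-ene-2,4-dione (triacylmethane, largely enolised)
Conditions: MgCl2 (1 equiv), pyridine (2 equiv), CH2Cl2, 0 °C → rt; cold 1 M HCl work-up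
Reagents that add atoms: none
Why: Magnesium-mediated soft enolisation turns the β-diketone into a chelate that undergoes C-acylation rather than O-acylation, and the weak base pyridine avoids vinylketene formation from 2.

Step 2
Reactants: 3 3-acetyl-6-methylhept-5-ene-2,4-dione
Product: 4 5-acetyl-2,2,6-trimethyl-2,3-dihydro-4H-pyran-4-one
Conditions: p-TsOH (10 mol %), toluene, 80 °C
Reagents that add atoms: none
Why: Acid-catalysed intramolecular oxa-Michael addition (6-endo-trig) of an enol oxygen to the protonated β,β-dimethyl enone is helped by the gem-dimethyl group, and the two acetyl groups of 3 are equivalent, so only one product can form.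

Step 3
Reactants: 5 2,4-dihydroxy-6-methylbenzoic acid (orsellinic acid)
Product: 6 tert-butyl 2,4-dihydroxy-6-methylbenzoate
Conditions: O-tert-butyl-N,N'-diisopropylisourea (3 equiv), THF, rt
Reagents that add atoms: O-tert-butyl-N,N'-diisopropylisourea, CC(C)NC(=NC(C)C)OC(C)(C)C
Why: Isourea esterification transfers the tert-butyl group to the carboxylate oxygen, so the crowded carbonyl carbon is never attacked, the phenols are too weakly acidic to activate the reagent, and room temperature avoids decarboxylation.

Step 4
Reactants: 6 tert-butyl 2,4-dihydroxy-6-methylbenzoate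
Product: 7 tert-butyl 2-hydroxy-4-methoxy-6-methylbenzoate
Conditions: MeI (1.05 equiv), K2CO3 (1.1 equiv), acetone, rt → 40 °C
Reagents that add atoms: iodomethane, CI
Why: Williamson etherification is selective for the 4-hydroxyl because the 2-hydroxyl is hydrogen-bonded to, and flanked by, the ester carbonyl, as is routine for orsellinates.

Step 5
Reactants: 7 tert-butyl 2-hydroxy-4-methoxy-6-methylbenzoate
Product: 8 tert-butyl 3-formyl-2-hydroxy-4-methoxy-6-methylbenzoate
Conditions: MgCl2 (2 equiv), Et3N (4 equiv), (CH2O)n (6 equiv), MeCN, reflux; cold 1 M HCl work-up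
Reagents that add atoms: paraformaldehyde (formaldehyde source), C=O
Why: Casnati–Skattebøl ortho-formylation delivers formaldehyde inside the magnesium phenoxide complex only ortho to the free hydroxyl, and C3 is the sole open ortho position, so methylating first fixes the regiochemistry while the basic medium spares the tert-butyl ester.

Step 6
Reactants: 8 tert-butyl 3-formyl-2-hydroxy-4-methoxy-6-methylbenzoate; 9 methyl bromoacetate
Product: 10 tert-butyl 3-formyl-4-methoxy-2-(2-methoxy-2-oxoethoxy)-6-methylbenzoate
Conditions: K2CO3 (1.5 equiv), DMF, rt
Reagents that add atoms: none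
Why: Williamson alkylation with a very reactive α-bromo ester places the future diaryl ether oxygen on an sp3 carbon, and a mild carbonate at room temperature keeps the product from closing to a benzofuran by intramolecular aldol condensation.

Step 7
Reactants: 10 tert-butyl 3-formyl-4-methoxy-2-(2-methoxy-2-oxoethoxy)-6-methylbenzoate
Product: 11 tert-butyl 3-(dimethoxymethyl)-4-methoxy-2-(2-methoxy-2-oxoethoxy)-6-methylbenzoate
Conditions: HC(OMe)3 (as solvent), camphorsulfonic acid (3 mol %), rt; Et3N quench
Reagents that add atoms: trimethyl orthoformate, COC(OC)OC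
Why: Orthoformate-driven acid-catalysed acetalisation masks the aldehyde, which would otherwise be the best acceptor for every enolate of the next step; catalytic acid at room temperature leaves the tert-butyl ester intact, and the acetal follows the alkylation because an ortho-hydroxy acetal would not be stable.

Step 8
Reactants: 4 5-acetyl-2,2,6-trimethyl-2,3-dihydro-4H-pyran-4-one; 11 tert-butyl 3-(dimethoxymethyl)-4-methoxy-2-(2-methoxy-2-oxoethoxy)-6-methylbenzoate
Product: 14 tert-butyl 3-(dimethoxymethyl)-2-[(7-hydroxy-2,2,5-trimethyl-4-oxochroman-6-yl)oxy]-4-methoxy-6-methylbenzoate, via Claisen triketone 12 (not isolated), via aldol adduct 13 (not isolated)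
Conditions: 4 (2.2 equiv), LiN(SiMe3)2 (2.2 equiv), THF, −78 → 0 °C; 11 (1 equiv), −78 → 0 °C; LiN(iPr)2 (4 equiv), −78 °C → rt; AcOH, rt
Reagents that add atoms: none
Why: Proposed new method: under equilibrating conditions LiN(SiMe3)2 takes a proton from the 6-methyl group of 4, the only site whose anion is shared by the C4 and the acetyl carbonyl, and the terminal carbon of this dienolate attacks the unhindered, inductively activated methyl ester of 11 (attack through C5 would give a quaternary triacylmethane that reverts), so that 12 forms and is held as its enolate. LiN(iPr)2 then removes a proton from the ArOCH2 group, and this second carbanion adds to the acetyl carbonyl, which sits cis to the side chain on the C5=C6 bond, in an allowed 6-(enolendo)-exo-trig closure to aldolate 13; protonation triggers loss of water because it delivers aromatic ring B. The closest known reaction types are the biomimetic Claisen–aldol aromatisations of poly-β-carbonyl chains, the terminal acylation of dioxinone dienolates followed by aromatisation to resorcylates, and condensations at the acidic methyl group of dehydroacetic acid and of 3-acyl-2-methylchromones. No stereocentre results, since the two transient ones of 13 vanish on dehydration. The selectivity needed is the direction of the aldol step, and it is secured because the new ketone of 12 is locked as an enolate and cannot accept the acetyl methyl carbanion, the acetyl group is twisted out of conjugation by its two neighbours and stays electrophilic, and the aryloxy oxygen makes its CH2 the most acidic position left. The benzoate is shielded by tert-butyl, methyl and aryloxy groups against Claisen attack and against five-membered Dieckmann closure, the acetal removes the aldehyde as acceptor, and any retro-oxa-Michael opening of ring D corrects itself because the resulting phenoxide re-adds to the enone to give the same chromanone.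

Step 9
Reactants: 14 tert-butyl 3-(dimethoxymethyl)-2-[(7-hydroxy-2,2,5-trimethyl-4-oxochroman-6-yl)oxy]-4-methoxy-6-methylbenzoate
Product: 15 3-formyl-2-[(7-hydroxy-2,2,5-trimethyl-4-oxochroman-6-yl)oxy]-4-methoxy-6-methylbenzoic acid
Conditions: CF3CO2H–CH2Cl2 (1:2), H2O (5 equiv), 0 °C → rt
Reagents that add atoms: water, O
Why: Acidolysis of the tert-butyl ester and hydrolysis of the very labile electron-rich aryl acetal occur together, while the diaryl ether, chromanone and methyl ether are inert to trifluoroacetic acid and the only free ring B position lies between two oxygens, too crowded for tert-butylation.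

Step 10
Reactants: 15 3-formyl-2-[(7-hydroxy-2,2,5-trimethyl-4-oxochroman-6-yl)oxy]-4-methoxy-6-methylbenzoic acid
Product: 16 O-methylmollicellin A (the depsidone with OMe in place of the ring A hydroxyl)
Conditions: (CF3CO)2O (3 equiv), toluene, 0 °C → rt
Reagents that add atoms: none
Why: Trifluoroacetic anhydride activates di-ortho-substituted benzoic acids well, and the neighbouring ring B phenol then closes ring C (7-exo-trig lactonisation), the standard depsidone closure from 2-(2-hydroxyaryloxy)benzoic acids.

Step 11
Reactants: 16 O-methylmollicellin A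
Product: 17 mollicellin A
Conditions: BCl3 (3 equiv), CH2Cl2, −78 → 0 °C; aqueous work-up
Reagents that add atoms: none
Why: In this chelation-controlled ether cleavage BCl3 binds the formyl oxygen and the adjacent methoxy oxygen and chloride removes the methyl group, a selective demethylation ortho to a carbonyl that leaves the lactone, the diaryl ether and ring D untouched.

Compound list
1 | pentane-2,4-dione | CC(=O)CC(C)=O | starting material
2 | 3-methylbut-2-enoyl chloride | CC(C)=CC(=O)Cl | starting material
3 | 3-acetyl-6-methylhept-5-ene-2,4-dione | CC(=O)C(C(C)=O)C(=O)C=C(C)C | intermediate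
4 | 5-acetyl-2,2,6-trimethyl-2,3-dihydro-4H-pyran-4-one | CC(=O)C1=C(C)OC(C)(C)CC1=O | intermediate
5 | 2,4-dihydroxy-6-methylbenzoic acid (orsellinic acid) | Cc1cc(O)cc(O)c1C(=O)O | starting material
6 | tert-butyl 2,4-dihydroxy-6-methylbenzoate | Cc1cc(O)cc(O)c1C(=O)OC(C)(C)C | intermediate
7 | tert-butyl 2-hydroxy-4-methoxy-6-methylbenzoate | Cc1cc(OC)cc(O)c1C(=O)OC(C)(C)C | intermediate
8 | tert-butyl 3-formyl-2-hydroxy-4-methoxy-6-methylbenzoate | Cc1cc(OC)c(C=O)c(O)c1C(=O)OC(C)(C)C | intermediate
9 | methyl bromoacetate | COC(=O)CBr | starting material
10 | tert-butyl 3-formyl-4-methoxy-2-(2-methoxy-2-oxoethoxy)-6-methylbenzoate | Cc1cc(OC)c(C=O)c(OCC(=O)OC)c1C(=O)OC(C)(C)C | intermediate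
11 | tert-butyl 3-(dimethoxymethyl)-4-methoxy-2-(2-methoxy-2-oxoethoxy)-6-methylbenzoate | Cc1cc(OC)c(C(OC)OC)c(OCC(=O)OC)c1C(=O)OC(C)(C)C | intermediate
12 | Claisen triketone: ring A aryl-O-CH2-C(=O)-CH2 attached to C6 of the 5-acetyl-2,2-dimethyl-2,3-dihydropyran-4-one | Cc1cc(OC)c(C(OC)OC)c(OCC(=O)CC2=C(C(C)=O)C(=O)CC(C)(C)O2)c1C(=O)OC(C)(C)C | intermediate (not isolated)
13 | aldol adduct: 6-aryloxy-5-hydroxy-2,2,5-trimethyl-5,6-dihydro-2H-chromene-4,7(3H,8H)-dione, diastereomer mixture, both stereocentres lost in the next event | Cc1cc(OC)c(C(OC)OC)c(OC2C(=O)CC3=C(C(=O)CC(C)(C)O3)C2(C)O)c1C(=O)OC(C)(C)C | intermediate (not isolated)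
14 | tert-butyl 3-(dimethoxymethyl)-2-[(7-hydroxy-2,2,5-trimethyl-4-oxochroman-6-yl)oxy]-4-methoxy-6-methylbenzoate | Cc1cc(OC)c(C(OC)OC)c(Oc2c(O)cc3OC(C)(C)CC(=O)c3c2C)c1C(=O)OC(C)(C)C | intermediate
15 | 3-formyl-2-[(7-hydroxy-2,2,5-trimethyl-4-oxochroman-6-yl)oxy]-4-methoxy-6-methylbenzoic acid | Cc1cc(OC)c(C=O)c(Oc2c(O)cc3OC(C)(C)CC(=O)c3c2C)c1C(=O)O | intermediate
16 | O-methylmollicellin A | Cc1cc(OC)c(C=O)c2c1C(=O)Oc1cc3c(c(C)c1O2)C(=O)CC(C)(C)O3 | intermediate
17 | mollicellin A | Cc1cc(O)c(C=O)c2c1C(=O)Oc1cc3c(c(C)c1O2)C(=O)CC(C)(C)O3 | target

Total step count: 11 (2 for the pyranone, 5 for the ring A ester, 4 from the union onward).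
Longest linear sequence: 9 steps (steps 3 to 11).

Steps most likely to fail

1. Step 8.
- Acylation by a well-stabilised dienolate may be slow, so that proton transfer to the ester takes over.
- Kinetic deprotonation may occur at C3 or at the acetyl methyl group.
- The aldol may close in the reverse sense.
- The ArOCH carbanion may close onto the benzoate.
- Lateral deprotonation of the ring A methyl group may use up base.
- Partial loss of the acetal in the quench would do no harm, since step 9 removes it anyway.

Fallback with known chemistry: make the ester bond of ring C first and the ether bond second. It sets out from 8 and 2 and rejoins the route at 16. Compound 8 is cleaved with CF3CO2H in CH2Cl2 to 3-formyl-2-hydroxy-4-methoxy-6-methylbenzoic acid F1. Commercial orcinol is monobrominated (NBS, MeCN, 0 °C) para to one hydroxyl to give 4-bromo-5-methylbenzene-1,3-diol F2. The one remaining position of F2 that is para to a hydroxyl is acylated by 2 (AlCl3, Friedel–Crafts acylation, then base-promoted oxa-Michael closure), giving 6-bromo-7-hydroxy-2,2,5-trimethylchroman-4-one F3. Esterification of F1 with the phenol of F3 ((CF3CO)2O, toluene) should give 6-bromo-2,2,5-trimethyl-4-oxochroman-7-yl 3-formyl-2-hydroxy-4-methoxy-6-methylbenzoate F4. An intramolecular Ullmann ether synthesis (CuI, N,N-dimethylglycine, Cs2CO3, dioxane, 100 °C) then joins the ring A phenoxide to the brominated carbon and gives 16.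

2. Step 5. The formylation may be sluggish because magnesium is held in the salicylate chelate and C3 lies between two oxygen substituents. O-methoxymethylation of the phenol may compete.

Fallback: carbon is delivered by a sigmatropic shift instead of electrophilic substitution (Gassman-type ortho-formylation), from 7 back to 8. 1,3-Dithiane is activated with N-chlorosuccinimide (CH2Cl2, −70 °C) and 7 is added, followed by Et3N. The aryloxysulfonium ylide undergoes a [2,3]-shift to the only free ortho carbon and should give tert-butyl 3-(1,3-dithian-2-yl)-2-hydroxy-4-methoxy-6-methylbenzoate F5. Alkylative hydrolysis (MeI, CaCO3, aqueous MeCN) unmasks 8.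

3. Step 2. Ring closure may stay incomplete against the strongly stabilised enol of the triacylmethane, or an acetyl group may be lost under acid.

Fallback: close ring D by carbonyl addition and dehydration instead of conjugate addition, from 1 back to 4. The dianion of 1 (NaH, then n-BuLi, THF, 0 °C) adds to acetone to give 6-hydroxy-6-methylheptane-2,4-dione F6. Magnesium-mediated C-acetylation (AcCl, MgCl2, pyridine, CH2Cl2) gives 3-acetyl-6-hydroxy-6-methylheptane-2,4-dione F7. With catalytic p-TsOH the tertiary hydroxyl adds to an acetyl carbonyl and water is lost, giving 4.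

Further compounds
F1 | step 8 | 3-formyl-2-hydroxy-4-methoxy-6-methylbenzoic acid | Cc1cc(OC)c(C=O)c(O)c1C(=O)O
F2 | step 8 | 4-bromo-5-methylbenzene-1,3-diol | Cc1cc(O)cc(O)c1Br
F3 | step 8 | 6-bromo-7-hydroxy-2,2,5-trimethylchroman-4-one | Cc1c(Br)c(O)cc2OC(C)(C)CC(=O)c12
F4 | step 8 | 6-bromo-2,2,5-trimethyl-4-oxochroman-7-yl 3-formyl-2-hydroxy-4-methoxy-6-methylbenzoate | Cc1cc(OC)c(C=O)c(O)c1C(=O)Oc1cc2OC(C)(C)CC(=O)c2c(C)c1Br
F5 | step 5 | tert-butyl 3-(1,3-dithian-2-yl)-2-hydroxy-4-methoxy-6-methylbenzoate | Cc1cc(OC)c(C2SCCCS2)c(O)c1C(=O)OC(C)(C)C
F6 | step 2 | 6-hydroxy-6-methylheptane-2,4-dione | CC(=O)CC(=O)CC(C)(C)O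
F7 | step 2 | 3-acetyl-6-hydroxy-6-methylheptane-2,4-dione | CC(=O)C(C(C)=O)C(=O)CC(C)(C)O
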